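**Plan**

- Feature used: in each chroman, ring A is a resorcinol with its oxygens at C7 and C8a (meta), the C4 carbon on C4a (ortho to the C8a oxygen) and only hydrogen at C5, C6 and C8. A vinylketene and an oxygen-substituted alkyne assemble exactly this pattern.
- Retrosynthesis: cut both O1–C2 bonds (phenoxide on a primary chloride). Then cut, in each ring A, C5–C6, C6–C7, C8–C8a and C4a–C8a, giving a bis(alpha-diazo enone) and two molecules of a silyloxyacetylene. Then cut the enone C=C bonds (cross-metathesis), the C3–C4 bonds (allylation of a bis(arylacetyl) imide) and the diaryl ether C–O bond (SNAr).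
- Forward: two ring B aldehydes are joined through the ether oxygen, both ends are homologated, allylated and carried to diazo enones, both rings A are built in one operation, and the two pyran rings close last, before deprotection.
- Stereochemistry: both C3 centres are set (R) in a two-fold Evans allylation with (R)-4-benzyloxazolidin-2-one; no later step makes or breaks a bond at C3.

Key step: step 15

Remark: every two-fold step is written for both ends of the C2-symmetric intermediate at once and so consumes two molecules of its partner or reagent per molecule of substrate; half of fluoride 4 is set aside for step 5 before step 4 is run; (triisopropylsilyloxy)acetylene is treated as a reagent to be made (step 14), not bought.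

**Route**

Step 1
Reactants: 1 3-fluorocatechol
Product: 2 4-fluoro-2,3-dihydroxybenzaldehyde
Conditions: MgCl2, Et3N, (CH2O)n, MeCN, reflux; aq. HCl
Reagents that add atoms: paraformaldehyde (as formaldehyde), C=O
Why: Magnesium-mediated ortho-formylation (Casnati–Skattebøl reaction) delivers formaldehyde within a magnesium phenoxide chelate only ortho to a phenol oxygen, and C6 of 1 is the single free ortho position, so the aldehyde should enter para to fluorine.

Step 2
Reactants: 2 4-fluoro-2,3-dihydroxybenzaldehyde
Product: 3 3-(benzyloxy)-4-fluoro-2-hydroxybenzaldehyde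
Conditions: NaH (2.2 equiv), DMSO, rt; BnBr (1.0 equiv); aq. HCl
Reagents that add atoms: benzyl bromide, BrCc1ccccc1
Why: In the disodium salt the 2-oxide is delocalised into and chelated by the neighbouring formyl group, so one equivalent of benzyl bromide should be taken up by the more nucleophilic 3-oxide (Williamson ether synthesis through the dianion).

Step 3
Reactants: 3 3-(benzyloxy)-4-fluoro-2-hydroxybenzaldehyde
Product: 4 3-(benzyloxy)-4-fluoro-2-methoxybenzaldehyde
Conditions: MeI, K2CO3, DMF, rt to 40 °C
Reagents that add atoms: iodomethane, CI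
Why: Williamson methylation of the remaining hydrogen-bonded salicyl hydroxyl, the only acidic site left.

Step 4
Reactants: 4 3-(benzyloxy)-4-fluoro-2-methoxybenzaldehyde
Product: 6 3-(benzyloxy)-4-hydroxy-2-methoxybenzaldehyde, via aryl sulfonylethyl ether 5 (not isolated)
Conditions: MeSO2CH2CH2OH, NaH, DMF, 0 to 40 °C; aq. HCl
Reagents that add atoms: 2-(methylsulfonyl)ethanol, CS(=O)(=O)CCO
Why: The alkoxide displaces fluoride para to the formyl group (SNAr through a Meisenheimer adduct) and the 2-sulfonylethyl aryl ether 5 then loses methyl vinyl sulfone by E1cB elimination under the same base, so the alcohol acts as a hydroxide surrogate that spares the aldehyde.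

Step 5
Reactants: 4 3-(benzyloxy)-4-fluoro-2-methoxybenzaldehyde; 6 3-(benzyloxy)-4-hydroxy-2-methoxybenzaldehyde
Product: 7 4,4'-oxybis[3-(benzyloxy)-2-methoxybenzaldehyde]
Conditions: Cs2CO3, DMSO, 120 °C
Reagents that add atoms: none
Why: SNAr diaryl ether formation in which the para-formyl group of 4 stabilises the Meisenheimer adduct and fluoride is the best leaving group for the addition-limited pathway (the pairing by which 4-fluorobenzaldehyde and 4-hydroxybenzaldehyde are joined), with the caesium phenoxide in a dipolar aprotic solvent compensating for the ortho substituents.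

Step 6
Reactants: 7 4,4'-oxybis[3-(benzyloxy)-2-methoxybenzaldehyde]
Product: 9 2,2'-{oxybis[3-(benzyloxy)-2-methoxy-4,1-phenylene]}diacetonitrile, via bis(N-formyl sulfonyl enamide) 8 (not isolated)
Conditions: TosMIC (2.4 equiv), KOtBu, DME, -35 °C; then MeOH, reflux
Reagents that add atoms: p-toluenesulfonylmethyl isocyanide (TosMIC), Cc1ccc(cc1)S(=O)(=O)C[N+]#[C-]
Why: van Leusen reductive cyanation, in which the TosMIC anion adds to each aldehyde, the oxazoline opens to the N-formyl sulfonyl enamide 8, and methanolysis of the formyl group with loss of sulfinate leaves the one-carbon-extended nitrile without any reagent that would touch the benzyl ethers.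

Step 7
Reactants: 9 2,2'-{oxybis[3-(benzyloxy)-2-methoxy-4,1-phenylene]}diacetonitrile
Product: 11 2,2'-{oxybis[3-(benzyloxy)-2-methoxy-4,1-phenylene]}diacetic acid, via bis(arylacetamide) 10 (not isolated)
Conditions: KOH, EtOH–H2O, reflux; aq. HCl
Reagents that add atoms: potassium hydroxide, [K+].[OH-]; water, O
Why: Base hydrolysis of an arylacetonitrile through the primary amide, to which aryl ethers are inert.

Step 8
Reactants: 11 2,2'-{oxybis[3-(benzyloxy)-2-methoxy-4,1-phenylene]}diacetic acid; 12 (R)-4-benzyloxazolidin-2-one (3 equiv)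
Product: 14 bis-imide of 11 in which each CO2H has become C(=O)N of an (R)-4-benzyloxazolidin-2-one, via bis(pivalic anhydride) 13 (not isolated)
Conditions: tBuCOCl (2.2 equiv), Et3N, THF, -20 °C; then LiCl (2.2 equiv), 12 (3 equiv), -20 °C to rt
Reagents that add atoms: none
Why: Each carboxylate is activated as its mixed pivalic anhydride and one molecule of the lithium-chloride-activated oxazolidinone per arm then attacks the unhindered arylacetyl carbonyl, so that two molecules of 12 are taken up by each molecule of 11 and the excess is recovered (N-acylation of an Evans auxiliary under mild amine conditions).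

Step 9
Reactants: 14 bis-imide
Product: 15 bis-imide bearing an allyl group at each alpha carbon, (2R) at both new centres, (4R) in both auxiliaries
Conditions: NaN(SiMe3)2 (2.2 equiv), THF, -78 °C; allyl iodide (6 equiv), -78 to -45 °C; AcOH quench at -78 °C
Reagents that add atoms: allyl iodide, C=CCI
Why: Evans asymmetric alkylation, in which each imide forms a sodium-chelated (Z)-enolate whose face on the side of the C4 benzyl group of the (R)-auxiliary is blocked, so allyl iodide enters from the open face and sets (R) at both new benzylic centres, with the minor diastereomers of the two-fold reaction removable by chromatography.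

Step 10
Reactants: 15 diallylated bis-imide
Product: 16 (2R,2'R)-2,2'-{oxybis[3-(benzyloxy)-2-methoxy-4,1-phenylene]}bis(pent-4-en-1-ol)
Conditions: LiBH4, H2O (2 equiv per imide), Et2O–THF, 0 °C
Reagents that add atoms: none
Why: Reductive cleavage of an N-acyloxazolidinone, in which borohydride attacks the exocyclic carbonyl, gives the primary alcohol and releases the auxiliary for recovery under conditions too weakly basic to epimerise the benzylic centres.

Step 11
Reactants: 16 (2R,2'R)-diol
Product: 17 bis{2-(benzyloxy)-4-[(2R)-1-chloropent-4-en-2-yl]-3-methoxyphenyl} ether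
Conditions: PPh3, N-chlorosuccinimide (premixed, 2.4 equiv each), THF, 0 °C to rt
Reagents that add atoms: N-chlorosuccinimide, ClN1C(=O)CCC1=O
Why: Appel-type chlorination by SN2 displacement of the alkoxyphosphonium group at the primary carbon, which leaves the adjacent stereocentre untouched; chloride is chosen as a modest leaving group so that the ortho-methoxy oxygen does not cyclise onto the side chain in later steps.

Step 12
Reactants: 17 (R,R)-dichloride; 18 methyl vinyl ketone (10 equiv)
Product: 19 (3E,3'E,6R,6'R)-6,6'-{oxybis[3-(benzyloxy)-2-methoxy-4,1-phenylene]}bis(7-chlorohept-3-en-2-one)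
Conditions: second-generation Hoveyda–Grubbs catalyst RuCl2(H2IMes)(=CH-C6H4-2-OiPr) (5 mol %), CH2Cl2, 40 °C
Reagents that add atoms: none
Why: Olefin cross-metathesis between a terminal alkene that homodimerises reversibly and an electron-poor enone that does not, driven by loss of ethylene and giving the (E)-enone without involving the homoallylic centre or the chloride.

Step 13
Reactants: 19 bis(methyl enone)
Product: 21 (3E,3'E,6R,6'R)-6,6'-{oxybis[3-(benzyloxy)-2-methoxy-4,1-phenylene]}bis(7-chloro-1-diazohept-3-en-2-one), via bis(trifluoroacetyl ketone) 20 (not isolated)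
Conditions: LiN(SiMe3)2, THF, -78 °C; CF3CO2CH2CF3; then MeSO2N3, Et3N, H2O, MeCN, rt
Reagents that add atoms: methanesulfonyl azide, CS(=O)(=O)N=[N+]=[N-]
Why: Detrifluoroacetylative diazo transfer, in which the kinetic cross-conjugated lithium enolate of each methyl ketone is C-acylated by trifluoroethyl trifluoroacetate, the activated 1,3-diketone 20 accepts the diazo group from the sulfonyl azide and the trifluoroacetyl group leaves as its sulfonamide, which avoids the pyrazoline formation that diazomethane would cause on an enoyl chloride.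

Step 14
Reactants: 22 acetylene
Product: 24 (triisopropylsilyloxy)acetylene, via lithium ethynolate 23 (not isolated)
Conditions: excess HC≡CH, nBuLi, THF, -78 °C; tBuOOLi (from tBuOOH and LiN(SiMe3)2), -78 to -20 °C; iPr3SiOTf, -78 to 0 °C; distillation
Reagents that add atoms: tert-butyl hydroperoxide, CC(C)(C)OO; triisopropylsilyl trifluoromethanesulfonate, CC(C)[Si](OS(=O)(=O)C(F)(F)F)(C(C)C)C(C)C
Why: Oxidation of a lithium acetylide by lithium tert-butyl peroxide (attack of the carbanion on the peroxide oxygen) gives the lithium ynolate, which the bulky silyl triflate captures on oxygen; this one-flask conversion of terminal alkynes into triisopropylsilyl ynol ethers is applied here to acetylene itself, held as its monolithium salt by excess acetylene at low temperature.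

Step 15
Reactants: 21 bis(alpha-diazo enone); 24 (triisopropylsilyloxy)acetylene (6 equiv)
Product: 28 bis{2-(benzyloxy)-4-[(2R)-1-chloro-3-(2-hydroxy-4-(triisopropylsilyloxy)phenyl)propan-2-yl]-3-methoxyphenyl} ether, via bis(vinylketene) 25 (not isolated), via bis(cyclobutenone) 26 (not isolated), via bis(dienylketene) 27 (not isolated)
Conditions: hv (medium-pressure Hg lamp, Pyrex filter, above 290 nm), ClCH2CH2Cl (dilute, 0.02 molar), 20 °C; then 80 °C in the dark
Reagents that add atoms: none
Why: Light expels N2 from each diazo ketone and the alkenyl group shifts to the carbene carbon (photochemical Wolff rearrangement, new C5–C6 bond) to give the (E)-vinylketene 25; the silyloxyalkyne then adds across the ketene C=C bond in a [2+2] cycloaddition, its unsubstituted carbon bonding to the ketene carbonyl carbon (C8–C8a) and its oxygen-bearing carbon to the former diazo carbon (C6–C7), to give the 4-alkenyl-3-silyloxycyclobutenone 26. Warming opens 26 in a reversible 4-electron electrocyclic reaction to the dienylketene 27, which closes ring A by a thermal disrotatory 6-electron electrocyclisation (C4a–C8a bond) and tautomerises to the phenol. The closest known reaction type is the Danheiser benzannulation in its photochemical Wolff variant with silyloxyalkynes, run here at two independent sites of one molecule. Each ring A is therefore closed by pericyclic closure of a ketene-terminated triene and not by a polar cyclisation; the sequence is neutral and creates no lasting stereocentre (the sp3 ring carbon of 26 is transient), so the preformed C3 centres and the primary chlorides are spectators. The one selectivity needed is the orientation of the [2+2] step, which the polarisation of the ynol ether secures: its nucleophilic CH carbon attacks the electrophilic ketene carbon, placing the silyloxy group meta to the new phenol oxygen (C7 against C8a) and the chain carbon ortho to it (C4a). The Pyrex cut-off keeps the aryl ether chromophores of ring B from absorbing.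

Step 16
Reactants: 28 bis(phenol) dichloride
Product: 29 bis{2-(benzyloxy)-3-methoxy-4-[(3R)-7-(triisopropylsilyloxy)chroman-3-yl]phenyl} ether
Conditions: K2CO3, DMF, 60 °C
Reagents that add atoms: none
Why: Intramolecular Williamson etherification in which each C8a phenoxide displaces the primary chloride in a 6-exo-tet closure of the pyran ring, the reacting carbon being C2 so that the C3 configuration is retained.

Step 17
Reactants: 29 bis(silyloxychroman)
Product: 30 bis{2-(benzyloxy)-4-[(3R)-7-hydroxychroman-3-yl]-3-methoxyphenyl} ether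
Conditions: Bu4NF, THF, 0 °C to rt; aq. NH4Cl
Reagents that add atoms: none
Why: Fluoride cleaves the aryl silyl ethers through formation of the strong Si–F bond, while benzyl ethers and the chroman rings are inert.

Step 18
Reactants: 30 bis(benzyl ether)
Product: 31 bis{2-hydroxy-4-[(3R)-7-hydroxychroman-3-yl]-3-methoxyphenyl} ether (the target)
Conditions: H2 (1 atm), 10% Pd/C, EtOAc–MeOH, rt
Reagents that add atoms: none
Why: Hydrogenolysis of the two aryl benzyl ethers over palladium on carbon, to which the diaryl ether, the methyl ethers and the non-benzylic O1–C2 bonds of the chromans are stable and under which the C3–H centres are not epimerised.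

**Compound list**

1 | 3-fluorocatechol | Oc1cccc(F)c1O | starting material
2 | 4-fluoro-2,3-dihydroxybenzaldehyde | O=Cc1ccc(F)c(O)c1O | intermediate
3 | 3-(benzyloxy)-4-fluoro-2-hydroxybenzaldehyde | O=Cc1ccc(F)c(OCc2ccccc2)c1O | intermediate
4 | 3-(benzyloxy)-4-fluoro-2-methoxybenzaldehyde | COc1c(C=O)ccc(F)c1OCc1ccccc1 | intermediate
5 | 3-(benzyloxy)-2-methoxy-4-[2-(methylsulfonyl)ethoxy]benzaldehyde | COc1c(C=O)ccc(OCCS(C)(=O)=O)c1OCc1ccccc1 | intermediate (not isolated)
6 | 3-(benzyloxy)-4-hydroxy-2-methoxybenzaldehyde | COc1c(C=O)ccc(O)c1OCc1ccccc1 | intermediate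
7 | 4,4'-oxybis[3-(benzyloxy)-2-methoxybenzaldehyde] | COc1c(C=O)ccc(Oc2ccc(C=O)c(OC)c2OCc2ccccc2)c1OCc1ccccc1 | intermediate
8 | bis(N-formyl sulfonyl enamide): each CHO of 7 as CH=C(SO2-p-tolyl)NHCHO | COc1c(C=C(NC=O)S(=O)(=O)c2ccc(C)cc2)ccc(Oc2ccc(C=C(NC=O)S(=O)(=O)c3ccc(C)cc3)c(OC)c2OCc2ccccc2)c1OCc1ccccc1 | intermediate (not isolated)
9 | 2,2'-{oxybis[3-(benzyloxy)-2-methoxy-4,1-phenylene]}diacetonitrile | COc1c(CC#N)ccc(Oc2ccc(CC#N)c(OC)c2OCc2ccccc2)c1OCc1ccccc1 | intermediate
10 | 2,2'-{oxybis[3-(benzyloxy)-2-methoxy-4,1-phenylene]}diacetamide | COc1c(CC(N)=O)ccc(Oc2ccc(CC(N)=O)c(OC)c2OCc2ccccc2)c1OCc1ccccc1 | intermediate (not isolated)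
11 | 2,2'-{oxybis[3-(benzyloxy)-2-methoxy-4,1-phenylene]}diacetic acid | COc1c(CC(=O)O)ccc(Oc2ccc(CC(=O)O)c(OC)c2OCc2ccccc2)c1OCc1ccccc1 | intermediate
12 | (R)-4-benzyloxazolidin-2-one | O=C1OC[C@@H](Cc2ccccc2)N1 | starting material
13 | bis(mixed pivalic anhydride) of 11 | COc1c(CC(=O)OC(=O)C(C)(C)C)ccc(Oc2ccc(CC(=O)OC(=O)C(C)(C)C)c(OC)c2OCc2ccccc2)c1OCc1ccccc1 | intermediate (not isolated)
14 | bis-imide: each acetic acid arm of 11 N-acylating an (R)-4-benzyloxazolidin-2-one | COc1c(CC(=O)N2C(=O)OC[C@H]2Cc2ccccc2)ccc(Oc2ccc(CC(=O)N3C(=O)OC[C@H]3Cc3ccccc3)c(OC)c2OCc2ccccc2)c1OCc1ccccc1 | intermediate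
15 | diallylated bis-imide: each arm a (2R)-2-arylpent-4-enoyl imide of the (4R)-auxiliary | COc1c([C@H](C(=O)N2C(=O)OC[C@H]2Cc2ccccc2)CC=C)ccc(Oc2ccc([C@H](C(=O)N3C(=O)OC[C@H]3Cc3ccccc3)CC=C)c(OC)c2OCc2ccccc2)c1OCc1ccccc1 | intermediate
16 | (2R,2'R)-2,2'-{oxybis[3-(benzyloxy)-2-methoxy-4,1-phenylene]}bis(pent-4-en-1-ol) | COc1c([C@H](CO)CC=C)ccc(Oc2ccc([C@H](CO)CC=C)c(OC)c2OCc2ccccc2)c1OCc1ccccc1 | intermediate
17 | bis{2-(benzyloxy)-4-[(2R)-1-chloropent-4-en-2-yl]-3-methoxyphenyl} ether | COc1c([C@H](CCl)CC=C)ccc(Oc2ccc([C@H](CCl)CC=C)c(OC)c2OCc2ccccc2)c1OCc1ccccc1 | intermediate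
18 | methyl vinyl ketone | CC(=O)C=C | starting material
19 | (3E,3'E,6R,6'R)-6,6'-{oxybis[3-(benzyloxy)-2-methoxy-4,1-phenylene]}bis(7-chlorohept-3-en-2-one) | COc1c([C@H](CCl)C/C=C/C(C)=O)ccc(Oc2ccc([C@H](CCl)C/C=C/C(C)=O)c(OC)c2OCc2ccccc2)c1OCc1ccccc1 | intermediate
20 | bis(trifluoroacetyl ketone): each C(=O)CH3 of 19 as C(=O)CH2C(=O)CF3 | COc1c([C@H](CCl)C/C=C/C(=O)CC(=O)C(F)(F)F)ccc(Oc2ccc([C@H](CCl)C/C=C/C(=O)CC(=O)C(F)(F)F)c(OC)c2OCc2ccccc2)c1OCc1ccccc1 | intermediate (not isolated)
21 | (3E,3'E,6R,6'R)-6,6'-{oxybis[3-(benzyloxy)-2-methoxy-4,1-phenylene]}bis(7-chloro-1-diazohept-3-en-2-one) | COc1c([C@H](CCl)C/C=C/C(=O)C=[N+]=[N-])ccc(Oc2ccc([C@H](CCl)C/C=C/C(=O)C=[N+]=[N-])c(OC)c2OCc2ccccc2)c1OCc1ccccc1 | intermediate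
22 | acetylene | C#C | starting material
23 | lithium ethynolate | [Li+].[O-]C#C | intermediate (not isolated)
24 | (triisopropylsilyloxy)acetylene | C#CO[Si](C(C)C)(C(C)C)C(C)C | intermediate
25 | bis(vinylketene): each end a (3E,6R)-6-aryl-7-chlorohepta-1,3-dien-1-one | COc1c([C@H](CCl)C/C=C/C=C=O)ccc(Oc2ccc([C@H](CCl)C/C=C/C=C=O)c(OC)c2OCc2ccccc2)c1OCc1ccccc1 | intermediate (not isolated)
26 | bis(cyclobutenone): each end a 4-[(1E,4R)-4-aryl-5-chloropent-1-enyl]-3-(triisopropylsilyloxy)cyclobut-2-en-1-one (ring sp3 carbon unassigned) | COc1c([C@H](CCl)C/C=C/C2C(=O)C=C2O[Si](C(C)C)(C(C)C)C(C)C)ccc(Oc2ccc([C@H](CCl)C/C=C/C3C(=O)C=C3O[Si](C(C)C)(C(C)C)C(C)C)c(OC)c2OCc2ccccc2)c1OCc1ccccc1 | intermediate (not isolated)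
27 | bis(dienylketene): each end an 8-aryl-9-chloro-3-(triisopropylsilyloxy)nona-1,3,5-trien-1-one, (5E), alkenyl group cis to the ketene arm at C3=C4 | COc1c([C@H](CCl)C/C=C/C=C(/O[Si](C(C)C)(C(C)C)C(C)C)\C=C=O)ccc(Oc2ccc([C@H](CCl)C/C=C/C=C(/O[Si](C(C)C)(C(C)C)C(C)C)\C=C=O)c(OC)c2OCc2ccccc2)c1OCc1ccccc1 | intermediate (not isolated)
28 | bis{2-(benzyloxy)-4-[(2R)-1-chloro-3-(2-hydroxy-4-(triisopropylsilyloxy)phenyl)propan-2-yl]-3-methoxyphenyl} ether | COc1c([C@H](CCl)Cc2ccc(O[Si](C(C)C)(C(C)C)C(C)C)cc2O)ccc(Oc2ccc([C@H](CCl)Cc3ccc(O[Si](C(C)C)(C(C)C)C(C)C)cc3O)c(OC)c2OCc2ccccc2)c1OCc1ccccc1 | intermediate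
29 | bis{2-(benzyloxy)-3-methoxy-4-[(3R)-7-(triisopropylsilyloxy)chroman-3-yl]phenyl} ether | COc1c([C@@H]2COc3cc(O[Si](C(C)C)(C(C)C)C(C)C)ccc3C2)ccc(Oc2ccc([C@@H]3COc4cc(O[Si](C(C)C)(C(C)C)C(C)C)ccc4C3)c(OC)c2OCc2ccccc2)c1OCc1ccccc1 | intermediate
30 | bis{2-(benzyloxy)-4-[(3R)-7-hydroxychroman-3-yl]-3-methoxyphenyl} ether | COc1c([C@@H]2COc3cc(O)ccc3C2)ccc(Oc2ccc([C@@H]3COc4cc(O)ccc4C3)c(OC)c2OCc2ccccc2)c1OCc1ccccc1 | intermediate
31 | bis{2-hydroxy-4-[(3R)-7-hydroxychroman-3-yl]-3-methoxyphenyl} ether (CNP0116832.1) | COc1c([C@@H]2COc3cc(O)ccc3C2)ccc(Oc2ccc([C@@H]3COc4cc(O)ccc4C3)c(OC)c2O)c1O | target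

**Step count and risks**

Total: 18 steps. Longest linear sequence: 17 steps (steps 1 to 13 and 15 to 18, from 3-fluorocatechol); step 14 is a one-step side branch.

Steps most likely to fail:

Step 15 (two-fold benzannulation). Two photochemical and thermal sequences must both run to completion in one molecule. One end may stall at the cyclobutenone stage. A vinylketene may be captured by a phenol already formed at the other end or in another molecule, which leads to esters and oligomers. The silyloxyalkyne may rearrange by a shift of silicon from oxygen to carbon, and the aromatic ethers may compete for light. The fallback gives up the construction of ring A and brings it in ready-made; it sets out from bis-imide 14 and returns at the target 31. Two-fold Evans alkylation of 14 (NaN(SiMe3)2, THF, -78 °C) with 2,4-bis(benzyloxy)benzyl bromide, under the same facial control, should give the doubly benzylated bis-imide F1. Reduction with LiBH4 should then give the diol F2, and PPh3 with N-chlorosuccinimide should convert it into the dichloride F3. Hydrogenolysis over Pd/C should remove all six benzyl groups to give the hexaphenol dichloride F4, and K2CO3 in DMF under argon should close both pyran rings to 31.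

Step 14 (silyloxyacetylene). Monolithium acetylide may disproportionate to the dilithium salt before it is oxidised. Unreacted acetylide may be silylated on carbon. The volatile product may be lost on isolation or may isomerise to a silylketene. The fallback masks the free alkyne position; it sets out from the bis(diazo enone) 21 and returns at 28. Commercial (trimethylsilyl)acetylene, a substituted terminal alkyne that is the standard substrate of the same oxidation and silylation sequence, should give 1-(triisopropylsilyloxy)-2-(trimethylsilyl)acetylene F5. Benzannulation of 21 with this alkyne under the conditions of step 15 should give the bis(2-alkyl-5-silyloxy-6-trimethylsilylphenol) F6, with silicon on the carbon that becomes C8. CF3CO2H in CH2Cl2 at 0 °C should then remove the arylsilane by ipso-protonation between the two oxygen substituents and return 28.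

Step 5 (diaryl ether). Substitution may be slow because the fluorine-bearing carbon has an ortho alkoxy donor and the phenoxide is hindered and delocalised into its para-formyl group. At the temperature then needed the aldehydes may degrade. The fallback removes the conjugation of the nucleophile; it sets out from phenol 6 and returns at 7. Acetalisation of 6 (ethylene glycol, cat. TsOH, toluene, water removal) should give 2-[3-(benzyloxy)-4-hydroxy-2-methoxyphenyl]-1,3-dioxolane F7, whose phenoxide is no longer tied to a carbonyl group. SNAr with 4 (K2CO3, DMF, 100 °C) should give the mono-acetal diaryl ether F8, and aqueous HCl in THF should release the second aldehyde and return 7.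

**Further compounds**

F1 | step 15 | bis-imide 14 bearing a 2,4-bis(benzyloxy)benzyl group at each alpha carbon, (2R) at both new centres | COc1c([C@H](C(=O)N2C(=O)OC[C@H]2Cc2ccccc2)Cc2ccc(OCc3ccccc3)cc2OCc2ccccc2)ccc(Oc2ccc([C@H](C(=O)N3C(=O)OC[C@H]3Cc3ccccc3)Cc3ccc(OCc4ccccc4)cc3OCc3ccccc3)c(OC)c2OCc2ccccc2)c1OCc1ccccc1
F2 | step 15 | (2R,2'R)-2,2'-{oxybis[3-(benzyloxy)-2-methoxy-4,1-phenylene]}bis{3-[2,4-bis(benzyloxy)phenyl]propan-1-ol} | COc1c([C@H](CO)Cc2ccc(OCc3ccccc3)cc2OCc2ccccc2)ccc(Oc2ccc([C@H](CO)Cc3ccc(OCc4ccccc4)cc3OCc3ccccc3)c(OC)c2OCc2ccccc2)c1OCc1ccccc1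
F3 | step 15 | bis{2-(benzyloxy)-4-[(2R)-1-[2,4-bis(benzyloxy)phenyl]-3-chloropropan-2-yl]-3-methoxyphenyl} ether | COc1c([C@H](CCl)Cc2ccc(OCc3ccccc3)cc2OCc2ccccc2)ccc(Oc2ccc([C@H](CCl)Cc3ccc(OCc4ccccc4)cc3OCc3ccccc3)c(OC)c2OCc2ccccc2)c1OCc1ccccc1
F4 | step 15 | bis{4-[(2R)-1-chloro-3-(2,4-dihydroxyphenyl)propan-2-yl]-2-hydroxy-3-methoxyphenyl} ether | COc1c([C@H](CCl)Cc2ccc(O)cc2O)ccc(Oc2ccc([C@H](CCl)Cc3ccc(O)cc3O)c(OC)c2O)c1O
F5 | step 14 | 1-(triisopropylsilyloxy)-2-(trimethylsilyl)acetylene | C[Si](C)(C)C#CO[Si](C(C)C)(C(C)C)C(C)C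
F6 | step 14 | bis{2-(benzyloxy)-4-[(2R)-1-chloro-3-(2-hydroxy-4-(triisopropylsilyloxy)-3-(trimethylsilyl)phenyl)propan-2-yl]-3-methoxyphenyl} ether | COc1c([C@H](CCl)Cc2ccc(O[Si](C(C)C)(C(C)C)C(C)C)c([Si](C)(C)C)c2O)ccc(Oc2ccc([C@H](CCl)Cc3ccc(O[Si](C(C)C)(C(C)C)C(C)C)c([Si](C)(C)C)c3O)c(OC)c2OCc2ccccc2)c1OCc1ccccc1
F7 | step 5 | 2-[3-(benzyloxy)-4-hydroxy-2-methoxyphenyl]-1,3-dioxolane | COc1c(C2OCCO2)ccc(O)c1OCc1ccccc1
F8 | step 5 | 3-(benzyloxy)-4-[2-(benzyloxy)-4-(1,3-dioxolan-2-yl)-3-methoxyphenoxy]-2-methoxybenzaldehyde | COc1c(C2OCCO2)ccc(Oc2ccc(C=O)c(OC)c2OCc2ccccc2)c1OCc1ccccc1
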